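Add links and first end groups, take the sum from the charge, and the leftover is what still lies undissolved.

all flasks: solid first end groups 28 mM

|  | second end groups | third end groups | remark | time |
|---|---|---|---|---|
| Thursday's | 19 mM | 14 mM (in portions, 2) | run made earlier; portions every 2.0 min |  |
| Monday's | 43 mM | 14 mM (in portions, 2) | run made earlier; portions every 2.0 min |  |
| Saturday's | 28.6 mM | 7 mM (in portions, 2) | run made earlier; portions every 2.0 min |  |
| flask | 28.6 mM | 14.0 mM (in portions, 2) | the portions of third end groups follow each other after 2.0 min, the first at the start | 80 min |

| run | time / min | links / % | first end groups / % |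
|---|---|---|---|
| Thursday's | 5.00 | 2.7 | 5.7 |
| Thursday's | 8.00 | 6.5 | 7.1 |
| Thursday's | 15.0 | 13.4 | 8.9 |
| Thursday's | 25.0 | 24.0 | 11.8 |
| Thursday's | 40.0 | 38.8 | 15.0 |
| Thursday's | 60.0 | 53.2 | 21.5 |
| Monday's | 4.00 | 2.8 | 3.1 |
| Monday's | 12.0 | 15.2 | 4.4 |
| Monday's | 25.0 | 34.6 | 5.7 |
| Monday's | 40.0 | 54.9 | 6.6 |
| Monday's | 50.0 | 68.9 | 7.8 |
| Monday's | 60.0 | 82.8 | 8.6 |
| Saturday's | 5.00 | 3.0 | 5.1 |
| Saturday's | 10.0 | 9.8 | 6.6 |
| Saturday's | 20.0 | 23.0 | 7.4 |
| Saturday's | 30.0 | 36.2 | 7.4 |
| Saturday's | 60.0 | 69.9 | 14.1 |

(readings scatter by 0.5 percentage points)

- solid first end groups is a solid; its amount is given per volume of the solution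
- at the start none of the solid first end groups is in solution
- first end groups means what is dissolved; the solid is not counted in it
- what has only dissolved of solid first end groups counts as not reacted
- the reaction counts as stopped when no species that holds the solid first end groups changes by six tenths of a point or more over the second half of the time

1. why nothing more happens at 80 min, or that something still does (for what has run out or reacted, a solid counts together with what of it has only dissolved) (all of the solid first end groups has reacted / it is still moving / the second end groups has run out first / forward and back rates have come level)
2. the links standing at 80 min, as a percentage of the solid first end groups charged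
3. the first end groups standing at 80 min, as a percentage of the solid first end groups charged

Saturday's run has the flask's c(second end groups) and half its third end groups. By 60.0 min its links (69.9%) and first end groups (14.1%) together give the feed, the average concentration of solid entering solution per minute: 0.392 mM min⁻¹. Thursday's and Monday's runs, with other c(second end groups), give 0.349 mM min⁻¹ and 0.427 mM min⁻¹.

Take Saturday's feed as steady, a zero-order supply. Then, by this estimate, c(solid first end groups) in the flask falls on a straight line and reaches zero at charge over feed, 71.4 min, earlier than the 80 min asked. So your reckoning says links and first end groups share the whole charge at the end. Saturday's run at 60.0 min still holds first end groups beside 9.03 mM of second end groups not in links, so you call the flask still moving.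

The forecast, with “The solid is gone near 75 min”, said it is still moving, with 85% links and 15% first end groups.

The flask gives: it is still moving, 81.7% links, 18.3% first end groups, 0% solid.

    first end groups + second end groups → links (k = 0.150 M⁻¹ s⁻¹)
    second end groups + third end groups → links of the second sort (k = 0.00430 M⁻¹ s⁻¹)
    solid first end groups ⇌ first end groups, rate k3*(cs3 - [first end groups]) while solid is left; crystals form when [first end groups] > cs3 (solubility = 13.0 mM, k = 6.20 × 10⁻⁴ s⁻¹)

The straight line puts 44.0% of the solid at 40.0 min, and the flask holds 41.3%. Links fall short mainly through the low solubility of first end groups, which also sets how fast it dissolves: the run without it reaches 94.7% links against 81.7%.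

Take the same flask with 7.0 mM of solid: reckoned at the feed, its solid lasts 17.9 min, inside the 80 min. Computed, that flask stands at >99.9% links and 0% first end groups.

Readings and results come from a simulation with made-up constants, noise included.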